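**Plan**

- Retrosynthesis: the seco acid 23 comes from the eight-membered lactone 22 (acyl C–O bond). 22 is traced back to the spiro dienone 19 by re-forming the C3–C1' bond. 19 is cut at C1'–C6' and C1'–C2' into coumaranone 11 and the C6 enynoate 17.
- Enabling feature: ring B is a catechol monoether whose ether carbon C1' lies between C2'–OH and C6'–CH2OH. C1' can therefore be C2 of a benzofuran-3(2H)-one, already bonded to the ether oxygen, carrying ring B as a spiro cyclohexa-2,4-dienone; C3 of that furanone is the ring-A carboxyl carbon.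
- Forward: ring A is dressed (O-alkylation, formylation, methallylation, hydration), the furanone ring closes by Dieckmann condensation, and ring B is annulated in step 13. The furanone ring is then opened by an aromatising retro-Claisen fragmentation, so the hindered diaryl ether is never made by arylation.
- Stereochemistry: the only stereocentre, the (R)-carbinol, is set by reagent-controlled Brown methallylboration and carried as a silyl ether. The spiro carbon forms unselectively and disappears on aromatisation.

Key step: step 13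

Assumption: the borane of the (−)-α-pinene series is taken to add to the Re face of aldehyde 4, as its allyl analogue does with aryl aldehydes; if the sense proves opposite, the enantiomeric reagent is used.
Assumption: 19 is carried forward as the mixture of its two spiro epimers, since both give 22.

Step 1
Reactants: 1 methyl 2,6-dihydroxybenzoate
Product: 2 methyl 2-hydroxy-6-(2-methoxy-2-oxoethoxy)benzoate
Conditions: BrCH2CO2Me (1.0 equiv), K2CO3 (1.0 equiv), acetone, rt
Reagents that add atoms: methyl bromoacetate, COC(=O)CBr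
Why: Williamson O-alkylation of a symmetrical diol whose remaining hydroxyl, once the first is etherified, is held in a hydrogen bond to the ester carbonyl and reacts more slowly, so one equivalent of bromide should give mainly the mono-ether.

Step 2
Reactants: 2 methyl 2-hydroxy-6-(2-methoxy-2-oxoethoxy)benzoate
Product: 3 methyl 3-formyl-2-hydroxy-6-(2-methoxy-2-oxoethoxy)benzoate
Conditions: MgCl2, Et3N, (CH2O)n, MeCN, reflux; then 1 M HCl
Reagents that add atoms: paraformaldehyde (as formaldehyde), C=O
Why: Casnati–Skattebøl ortho-formylation, in which the magnesium phenoxide delivers formaldehyde only to the single free position ortho to the hydroxyl (C3, also para to the ether oxygen) and a second formaldehyde oxidises the benzylic alkoxide to the aldehyde by hydride transfer.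

Step 3
Reactants: 3 methyl 3-formyl-2-hydroxy-6-(2-methoxy-2-oxoethoxy)benzoate
Product: 4 methyl 3-formyl-2-methoxy-6-(2-methoxy-2-oxoethoxy)benzoate
Conditions: MeI, K2CO3, DMF, rt
Reagents that add atoms: iodomethane, CI
Why: Williamson methylation of the only acidic site, the chelated phenol, under conditions too mild to enolise the aryloxyacetate.

Step 4
Reactants: 4 methyl 3-formyl-2-methoxy-6-(2-methoxy-2-oxoethoxy)benzoate
Product: 6 methyl 3-[(1R)-1-hydroxy-3-methylbut-3-en-1-yl]-2-methoxy-6-(2-methoxy-2-oxoethoxy)benzoate, via O-diisopinocampheylboryl ether 5 (not isolated)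
Conditions: (+)-Ipc2BOMe [from (−)-α-pinene], methallylMgCl, Et2O, 0 °C → rt; then 4, −78 °C; then 3 M NaOAc, 30% H2O2, 0 °C → rt
Reagents that add atoms: methallylmagnesium chloride, CC(=C)C[Mg]Cl
Why: Brown methallylboration through a closed chair transition state, in which the B-methallyl borane with isopinocampheyl groups of the (−)-α-pinene series adds to the Re face of the aryl aldehyde and so sets the (R)-carbinol, the esters being inert to the borane at −78 °C and to the buffered peroxide that frees the alcohol from 5.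

Step 5
Reactants: 6 methyl 3-[(1R)-1-hydroxy-3-methylbut-3-en-1-yl]-2-methoxy-6-(2-methoxy-2-oxoethoxy)benzoate
Product: 7 methyl 3-[(1R)-1-[(tert-butyldimethylsilyl)oxy]-3-methylbut-3-en-1-yl]-2-methoxy-6-(2-methoxy-2-oxoethoxy)benzoate
Conditions: TBSOTf, 2,6-lutidine, CH2Cl2, −78 → 0 °C
Reagents that add atoms: tert-butyldimethylsilyl triflate, CC(C)(C)[Si](C)(C)OS(=O)(=O)C(F)(F)F
Why: Silyl ether formation with a silyl triflate and a hindered base protects the hindered benzylic alcohol without ionising it and gives a group that fluoride removes at the end without acid.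

Step 6
Reactants: 7 methyl 3-[(1R)-1-[(tert-butyldimethylsilyl)oxy]-3-methylbut-3-en-1-yl]-2-methoxy-6-(2-methoxy-2-oxoethoxy)benzoate
Product: 8 methyl 3-[(1R)-1-[(tert-butyldimethylsilyl)oxy]-3-hydroxy-3-methylbutyl]-2-methoxy-6-(2-methoxy-2-oxoethoxy)benzoate
Conditions: Co(acac)2 (20 mol %), PhSiH3, O2 (1 atm), THF, rt
Reagents that add atoms: dioxygen, O=O
Why: Mukaiyama hydration (cobalt-hydride hydrogen-atom transfer, capture of the tertiary radical by O2, reduction of the peroxide by the silane) gives the Markovnikov tertiary alcohol from the 1,1-disubstituted alkene and leaves esters, silyl ether and stereocentre untouched.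

Step 7
Reactants: 8 methyl 3-[(1R)-1-[(tert-butyldimethylsilyl)oxy]-3-hydroxy-3-methylbutyl]-2-methoxy-6-(2-methoxy-2-oxoethoxy)benzoate
Product: 9 methyl 5-[(1R)-1-[(tert-butyldimethylsilyl)oxy]-3-hydroxy-3-methylbutyl]-3-hydroxy-4-methoxy-1-benzofuran-2-carboxylate
Conditions: LiHMDS (3.2 equiv), THF, −78 → 0 °C; then AcOH
Reagents that add atoms: none
Why: Dieckmann condensation in which the lithium enolate of the aryloxyacetate closes the five-membered ring on the ortho benzoate (5-exo-trig) and the product is held as its aromatic enolate, the lithium tertiary alkoxide being a spectator because a silyl shift to the more hindered tertiary oxygen is not favoured.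

Step 8
Reactants: 9 methyl 5-[(1R)-1-[(tert-butyldimethylsilyl)oxy]-3-hydroxy-3-methylbutyl]-3-hydroxy-4-methoxy-1-benzofuran-2-carboxylate
Product: 11 5-[(1R)-1-[(tert-butyldimethylsilyl)oxy]-3-hydroxy-3-methylbutyl]-4-methoxy-1-benzofuran-3(2H)-one, via benzofuran-2-carboxylic acid 10 (not isolated)
Conditions: NaOH, MeOH/H2O, 65 °C; then AcOH to pH 4–5, 45 °C
Reagents that add atoms: none
Why: Classical coumaranone synthesis by saponification of the enolised β-keto ester and decarboxylation of the β-keto acid tautomer of 10 on gentle acidification, conditions that the secondary silyl ether and the tertiary alcohol should tolerate.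

Step 9
Reactants: 12 methyl but-2-ynoate
Product: 13 methyl (2Z)-3-iodobut-2-enoate
Conditions: NaI, AcOH, 115 °C
Reagents that add atoms: sodium iodide, [Na+].[I-]
Why: Hydroiodination of an ynoate by conjugate addition of iodide and anti protonation is an established route to the (Z)-β-iodoenoate.

Step 10
Reactants: 13 methyl (2Z)-3-iodobut-2-enoate; 14 tert-butyldimethyl(prop-2-yn-1-yloxy)silane
Product: 15 methyl (2Z)-6-[(tert-butyldimethylsilyl)oxy]-3-methylhex-2-en-4-ynoate
Conditions: PdCl2(PPh3)2 (2 mol %), CuI (4 mol %), Et3N, THF, rt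
Reagents that add atoms: none
Why: Sonogashira coupling of a vinyl iodide with a terminal alkyne proceeds at room temperature with retention of the alkene geometry.

Step 11
Reactants: 15 methyl (2Z)-6-[(tert-butyldimethylsilyl)oxy]-3-methylhex-2-en-4-ynoate
Product: 16 (2Z)-6-[(tert-butyldimethylsilyl)oxy]-3-methylhex-2-en-4-ynoic acid
Conditions: LiOH, THF/H2O, 0 °C → rt; then 1 M HCl to pH 3, 0 °C
Reagents that add atoms: lithium hydroxide, [Li+].[OH-]
Why: Ester saponification, to which the silyl ether and the Z-enyne are stable in the cold, as they are to brief acidification.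

Step 12
Reactants: 16 (2Z)-6-[(tert-butyldimethylsilyl)oxy]-3-methylhex-2-en-4-ynoic acid
Product: 17 1,1,1,3,3,3-hexafluoropropan-2-yl (2Z)-6-[(tert-butyldimethylsilyl)oxy]-3-methylhex-2-en-4-ynoate
Conditions: (CF3)2CHOH, EDC·HCl, DMAP (10 mol %), CH2Cl2, 0 °C → rt
Reagents that add atoms: 1,1,1,3,3,3-hexafluoropropan-2-ol, OC(C(F)(F)F)C(F)(F)F
Why: Steglich-type carbodiimide esterification gives the activated yet chromatographable hexafluoroisopropyl ester that the annulation requires.

Step 13
Reactants: 11 5-[(1R)-1-[(tert-butyldimethylsilyl)oxy]-3-hydroxy-3-methylbutyl]-4-methoxy-1-benzofuran-3(2H)-one; 17 1,1,1,3,3,3-hexafluoropropan-2-yl (2Z)-6-[(tert-butyldimethylsilyl)oxy]-3-methylhex-2-en-4-ynoate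
Product: 19 5-[(1R)-1-[(tert-butyldimethylsilyl)oxy]-3-hydroxy-3-methylbutyl]-6'-{[(tert-butyldimethylsilyl)oxy]methyl}-4-methoxy-4'-methyl-3H-spiro[1-benzofuran-2,1'-cyclohexa[3,5]diene]-2',3-dione (grisa-3',5'-diene-2',3-dione as both spiro epimers), via open-chain 2Z,4Z-dienoate 18 (not isolated)
Conditions: 17 (1.2 equiv), Cs2CO3 (0.3 equiv), 4 Å MS, MeCN, 0 °C → rt, Ar
Reagents that add atoms: none
Why: Proposed new method: carbonate generates the aromatic benzofuran-3-olate of 11, whose soft C2 adds to the δ-carbon of enynoate 17 (the alkyne terminus bearing CH2OTBS), γ-protonation of the allenyl enolate gives dienoate 18, and re-ionisation of its C2–H gives a push–pull trienolate whose 2Z,4Z form acylates C2 on the ester carbonyl with loss of hexafluoroisopropoxide. The closest known reactions are the double-Michael spiroannulation of benzofuran-3(2H)-ones with alkynyl vinyl ketones to grisans, 1,6-additions of stabilised carbanions to 2-en-4-ynoates, and Michael addition–acyl substitution cascades of α,β-unsaturated activated esters. Ring B closes by a 6-exo-trig Dieckmann-type acylation that forms C1'–C2' after the intermolecular conjugate addition has formed C1'–C6'. The only new stereocentre is the spiro carbon, which is not controlled and is erased when ring B aromatises. The step needs δ- rather than β-attack (the β-carbon carries a methyl group and would become quaternary), C- rather than O-reactivity of the ambident enolate (soft alkyne terminus, conjugated ester only weakly acylating) and a cisoid diene (supplied by the freely equilibrating trienolate). The hexafluoroisopropyl ester replaces a simple alkyl ester because 19 is a non-enolisable 1,3-diketone, so that a methoxide leaving group would make the acylation uphill and would cleave 19 by retro-Claisen attack, whereas hexafluoroisopropoxide (pKa of the alcohol about 9) is a good nucleofuge and a poor nucleophile.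

Step 14
Reactants: 19 5-[(1R)-1-[(tert-butyldimethylsilyl)oxy]-3-hydroxy-3-methylbutyl]-6'-{[(tert-butyldimethylsilyl)oxy]methyl}-4-methoxy-4'-methyl-3H-spiro[1-benzofuran-2,1'-cyclohexa[3,5]diene]-2',3-dione
Product: 22 3-[(1R)-1,3-dihydroxy-3-methylbutyl]-11-hydroxy-4-methoxy-9-methyl-5H,7H-dibenzo[b,g][1,5]dioxocin-5-one, via hydroxymethyl spirodienone 20 (not isolated), via mono-silylated lactone 21 (not isolated)
Conditions: TBAF (4 equiv), THF, 0 °C → rt; then AcOH
Reagents that add atoms: none
Why: Fluoride desilylation of the primary silyl ether gives the alkoxide of 20, which can reach only the C3 carbonyl (five-membered hemiketal) and triggers a retro-Claisen fragmentation of the non-enolisable 1,3-diketone with the ring-B phenolate as leaving group, the known nucleophilic cleavage of grisadienediones to diaryl ethers in intramolecular form, after which excess fluoride removes the secondary silyl ether of 21.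

Step 15
Reactants: 22 3-[(1R)-1,3-dihydroxy-3-methylbutyl]-11-hydroxy-4-methoxy-9-methyl-5H,7H-dibenzo[b,g][1,5]dioxocin-5-one
Product: 23 6-[2-hydroxy-6-(hydroxymethyl)-4-methylphenoxy]-3-[(1R)-1,3-dihydroxy-3-methylbutyl]-2-methoxybenzoic acid
Conditions: LiOH, THF/H2O, rt → 40 °C; then 1 M HCl to pH 3–4, 0 °C
Reagents that add atoms: lithium hydroxide, [Li+].[OH-]
Why: Saponification of the eight-membered benzylic lactone followed by cold, mild acidification should give the seco acid without ionising the acid-sensitive benzylic carbinol.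

**Compound list**

1 | methyl 2,6-dihydroxybenzoate | COC(=O)c1c(O)cccc1O | starting material
2 | methyl 2-hydroxy-6-(2-methoxy-2-oxoethoxy)benzoate | COC(=O)COc1cccc(O)c1C(=O)OC | intermediate
3 | methyl 3-formyl-2-hydroxy-6-(2-methoxy-2-oxoethoxy)benzoate | COC(=O)COc1ccc(C=O)c(O)c1C(=O)OC | intermediate
4 | methyl 3-formyl-2-methoxy-6-(2-methoxy-2-oxoethoxy)benzoate | COC(=O)COc1ccc(C=O)c(OC)c1C(=O)OC | intermediate
5 | O-diisopinocampheylboryl ether of 6 (isopinocampheyl groups of the (−)-α-pinene series) | COC(=O)COc1ccc([C@H](OB([C@H]2C[C@H]3C[C@@H]([C@@H]2C)C3(C)C)[C@H]4C[C@H]5C[C@@H]([C@@H]4C)C5(C)C)CC(C)=C)c(OC)c1C(=O)OC | intermediate (not isolated)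
6 | methyl 3-[(1R)-1-hydroxy-3-methylbut-3-en-1-yl]-2-methoxy-6-(2-methoxy-2-oxoethoxy)benzoate | COC(=O)COc1ccc([C@H](O)CC(C)=C)c(OC)c1C(=O)OC | intermediate
7 | methyl 3-[(1R)-1-[(tert-butyldimethylsilyl)oxy]-3-methylbut-3-en-1-yl]-2-methoxy-6-(2-methoxy-2-oxoethoxy)benzoate | COC(=O)COc1ccc([C@H](O[Si](C)(C)C(C)(C)C)CC(C)=C)c(OC)c1C(=O)OC | intermediate
8 | methyl 3-[(1R)-1-[(tert-butyldimethylsilyl)oxy]-3-hydroxy-3-methylbutyl]-2-methoxy-6-(2-methoxy-2-oxoethoxy)benzoate | COC(=O)COc1ccc([C@H](O[Si](C)(C)C(C)(C)C)CC(C)(C)O)c(OC)c1C(=O)OC | intermediate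
9 | methyl 5-[(1R)-1-[(tert-butyldimethylsilyl)oxy]-3-hydroxy-3-methylbutyl]-3-hydroxy-4-methoxy-1-benzofuran-2-carboxylate | COC(=O)c1oc2ccc([C@H](O[Si](C)(C)C(C)(C)C)CC(C)(C)O)c(OC)c2c1O | intermediate
10 | 5-[(1R)-1-[(tert-butyldimethylsilyl)oxy]-3-hydroxy-3-methylbutyl]-3-hydroxy-4-methoxy-1-benzofuran-2-carboxylic acid | OC(=O)c1oc2ccc([C@H](O[Si](C)(C)C(C)(C)C)CC(C)(C)O)c(OC)c2c1O | intermediate (not isolated)
11 | 5-[(1R)-1-[(tert-butyldimethylsilyl)oxy]-3-hydroxy-3-methylbutyl]-4-methoxy-1-benzofuran-3(2H)-one | COc1c([C@H](O[Si](C)(C)C(C)(C)C)CC(C)(C)O)ccc2OCC(=O)c12 | intermediate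
12 | methyl but-2-ynoate | CC#CC(=O)OC | starting material
13 | methyl (2Z)-3-iodobut-2-enoate | COC(=O)/C=C(/C)I | intermediate
14 | tert-butyldimethyl(prop-2-yn-1-yloxy)silane | C#CCO[Si](C)(C)C(C)(C)C | starting material
15 | methyl (2Z)-6-[(tert-butyldimethylsilyl)oxy]-3-methylhex-2-en-4-ynoate | COC(=O)/C=C(/C)C#CCO[Si](C)(C)C(C)(C)C | intermediate
16 | (2Z)-6-[(tert-butyldimethylsilyl)oxy]-3-methylhex-2-en-4-ynoic acid | OC(=O)/C=C(/C)C#CCO[Si](C)(C)C(C)(C)C | intermediate
17 | 1,1,1,3,3,3-hexafluoropropan-2-yl (2Z)-6-[(tert-butyldimethylsilyl)oxy]-3-methylhex-2-en-4-ynoate | FC(F)(F)C(OC(=O)/C=C(/C)C#CCO[Si](C)(C)C(C)(C)C)C(F)(F)F | intermediate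
18 | 1,1,1,3,3,3-hexafluoropropan-2-yl (2Z,4Z)-5-{5-[(1R)-1-[(tert-butyldimethylsilyl)oxy]-3-hydroxy-3-methylbutyl]-4-methoxy-3-oxo-2,3-dihydro-1-benzofuran-2-yl}-6-[(tert-butyldimethylsilyl)oxy]-3-methylhexa-2,4-dienoate (C2 of the furanone unspecified) | FC(F)(F)C(OC(=O)/C=C(/C)\C=C(\CO[Si](C)(C)C(C)(C)C)/C1Oc2ccc([C@H](O[Si](C)(C)C(C)(C)C)CC(C)(C)O)c(OC)c2C1=O)C(F)(F)F | intermediate (not isolated)
19 | 5-[(1R)-1-[(tert-butyldimethylsilyl)oxy]-3-hydroxy-3-methylbutyl]-6'-{[(tert-butyldimethylsilyl)oxy]methyl}-4-methoxy-4'-methyl-3H-spiro[1-benzofuran-2,1'-cyclohexa[3,5]diene]-2',3-dione (spiro centre unspecified) | COc1c([C@H](O[Si](C)(C)C(C)(C)C)CC(C)(C)O)ccc2OC3(C(=O)C=C(C)C=C3CO[Si](C)(C)C(C)(C)C)C(=O)c12 | intermediate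
20 | 5-[(1R)-1-[(tert-butyldimethylsilyl)oxy]-3-hydroxy-3-methylbutyl]-6'-(hydroxymethyl)-4-methoxy-4'-methyl-3H-spiro[1-benzofuran-2,1'-cyclohexa[3,5]diene]-2',3-dione | COc1c([C@H](O[Si](C)(C)C(C)(C)C)CC(C)(C)O)ccc2OC3(C(=O)C=C(C)C=C3CO)C(=O)c12 | intermediate (not isolated)
21 | 3-[(1R)-1-[(tert-butyldimethylsilyl)oxy]-3-hydroxy-3-methylbutyl]-11-hydroxy-4-methoxy-9-methyl-5H,7H-dibenzo[b,g][1,5]dioxocin-5-one | COc1c([C@H](O[Si](C)(C)C(C)(C)C)CC(C)(C)O)ccc2Oc3c(O)cc(C)cc3COC(=O)c12 | intermediate (not isolated)
22 | 3-[(1R)-1,3-dihydroxy-3-methylbutyl]-11-hydroxy-4-methoxy-9-methyl-5H,7H-dibenzo[b,g][1,5]dioxocin-5-one | COc1c([C@H](O)CC(C)(C)O)ccc2Oc3c(O)cc(C)cc3COC(=O)c12 | intermediate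
23 | 6-[2-hydroxy-6-(hydroxymethyl)-4-methylphenoxy]-3-[(1R)-1,3-dihydroxy-3-methylbutyl]-2-methoxybenzoic acid (CNP0452050.1) | COc1c([C@H](O)CC(C)(C)O)ccc(Oc2c(O)cc(C)cc2CO)c1C(=O)O | target

**Step count and risks**

Total: 15 steps. Longest linear sequence: 11 steps (steps 1–8, then 13–15); the enynoate branch (steps 9–12) is four steps.

Steps most likely to fail:

1. Step 13 (proposed new method). The ambident benzofuranolate may be acylated on oxygen by the activated ester instead of adding through carbon. The sequence may also stall at the open-chain adduct, or the product may be cleaved by base before isolation.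

2. Step 14. The tethered alkoxide may add to the C3 carbonyl too slowly, so that the dienone is consumed by fluoride- or alkoxide-induced side reactions, or the fragmentation may be incomplete before the second desilylation. The fallback uses an external nucleophile and reverses the order of events; it sets out from 19 and comes back at 23. Aqueous LiOH in THF at 0 °C adds hydroxide to C3 and the same aromatising retro-Claisen cleavage gives the bis-silylated seco acid F1. TBAF then removes both silyl groups to give 23 directly.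

3. Step 2. Electrophilic substitution of the magnesium phenoxide may be slow because the ortho ester withdraws electron density and competes for chelation, and long heating favours methoxymethyl ether formation. The fallback formylates before the ether is installed; it sets out from 1 and comes back at 3. Rieche formylation (Cl2CHOMe, TiCl4, CH2Cl2, 0 °C) of symmetrical 1, which has only one kind of activated position, gives methyl 3-formyl-2,6-dihydroxybenzoate F2. Mono-alkylation with methyl bromoacetate (KHCO3, DMF, rt) at the hydroxyl para to the formyl group, the one not flanked by two carbonyls, then gives 3.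

**Further compounds**

F1 | step 14 | 6-[2-{[(tert-butyldimethylsilyl)oxy]methyl}-6-hydroxy-4-methylphenoxy]-3-[(1R)-1-[(tert-butyldimethylsilyl)oxy]-3-hydroxy-3-methylbutyl]-2-methoxybenzoic acid | COc1c([C@H](O[Si](C)(C)C(C)(C)C)CC(C)(C)O)ccc(Oc2c(O)cc(C)cc2CO[Si](C)(C)C(C)(C)C)c1C(=O)O
F2 | step 2 | methyl 3-formyl-2,6-dihydroxybenzoate | COC(=O)c1c(O)ccc(C=O)c1O
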